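## The problem

Violacene (21) is a single cyclohexane in which four of the six ring carbons are stereocentres, so every stereochemical decision has to be taken on the ring itself. C1 is an all-carbon quaternary centre (methyl and (E)-2-chlorovinyl), C3 is fully substituted with chlorine and a bromomethyl group, C4 and C6 are secondary chlorides, and C2 and C5 are methylenes. The chlorines at C3, C4 and C6 all lie on the face that carries the chlorovinyl group. The C3/C4 dichloride is therefore cis and cannot come from anti addition of chlorine to an alkene, and both secondary chlorides are neopentylic (C4 next to C3, C6 next to C1), which makes substitution slow and elimination or rearrangement easy. The stereocentres can be chained: an oxygen at C6 can steer the construction of C1 on a small ring, C1 and C6 together can decide the face of a C4 carbonyl, the C4 carbinol can pass its configuration to C3 in a rearrangement, and the C6 oxygen can later shield one face of a C4 ketone. The halogens limit the reagents: the tertiary C3 chloride and any β-halo or β-silyloxy carbonyl intermediate eliminate with base, and the vinyl chloride and primary bromide would not survive dissolving metals, hydrogenation or warm nucleophilic hydride. The enabling feature is that C3, with Cl and CH2Br, sits between the methylene C2 and a carbon (C4) that can be a carbonyl. An α-chloro-α-(bromomethyl) ketone is what a bromonium ion produces from a 1-chlorovinyl carbinol when a ring carbon migrates, and on a cyclopentanol that migration also builds the six-membered ring.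

## Retrosynthesis

**C6–Cl and C4–Cl.** The two secondary C–Cl bonds of 21 are cut back to C–O bonds of opposite configuration, first at C6 (alcohol 20, from silyl ether 19) and then at C4 (alcohol 17), with N-chlorosuccinimide 18 as the chlorine source. An alkene-based entry is excluded because the C3/C4 pair is cis and C4/C6 are 1,3-related, whereas oxygen at C6 is needed earlier as a control element and oxygen at C4 is what the ring-forming step leaves behind. The two substitutions are separated because a free cis-4,6-diol could tie up the activating reagent and because the C6 silyl ether is still needed to steer the step before. The forward reactions must invert two hindered secondary carbons without elimination and without bridging by the C3 chlorine.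

**C4–H.** Alcohol 17 is traced to ketone 16. This removes one stereocentre and exposes the α-chloro-α-(bromomethyl) ketone. The forward reduction must deliver hydrogen to the face of C4 opposite the C6 silyloxy group, so that the hydroxyl is cis to the C6 oxygen and trans to the C3 chlorine.

**C2–C3 and CH2–Br (key cut).** In 16 the C2–C3 bond and the C–Br bond are cut and C2 is reattached to C4, which gives the cyclopentanol 14 with a 1-chlorovinyl group on C4, and N-bromosuccinimide 15. The neighbouring cuts (C3–C4 by an enolate or dipole, or stepwise α-functionalisation of a preformed cyclohexanone) would have to tell C3 from C5 and build the halogenated quaternary carbon in several operations. The rearrangement delivers chlorine, bromomethyl and both ring bonds of C3 at once and leaves the carbonyl exactly where the last chlorine must go. The precursor is a cyclopentane without C3 stereochemistry and without bromine. The forward step must choose the 1-chlorovinyl alkene over the 2-chlorovinyl alkene, migrate C2 and not C5, and relay the C4 configuration to C3.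

**C3–C4.** Carbinol 14 is cut between the ring and the 1-chlorovinyl group to ketone 11 and 1-chloroethenyllithium 13, made from chloroethene 12. This is the only two-carbon nucleophile that already carries the chlorine on the right carbon. The addition must occur from the face opposite the C6 silyloxy group and the C1 methyl.

**The chlorovinyl double bond.** The (E)-2-chlorovinyl group of 11 is cut at its C=C bond to aldehyde 9 and chloroform 10, and 9 is traced through ozonide 8 to the vinyl ketone 7. A 2-chlorovinyl metal reagent would lose chloride to give an alkyne, so a plain vinyl group is carried in as a surrogate for the formyl group. The olefination must distinguish the aldehyde from the ring ketone and give the (E)-isomer.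

**C1–vinyl.** Ketone 7 is cut at the bond from C1 to the vinyl group, giving enone 4 and vinylmagnesium bromide 5, with the silyl enol ether 6 as the primary adduct. Conjugate addition anti to the neighbouring silyloxy group is the most reliable way to set a quaternary centre relative to an existing oxygen on a five-membered ring. The forward step has to overcome the β,β-disubstitution of the enone.

**C1–CH3.** Enone 4 is cut at its methyl group to the silyl enol ether 3 and further to the commercial enone 1 and methylmagnesium bromide 2: methyl is added and the enone is regenerated by oxidation. Methyl must come first and vinyl second, because the second group enters anti to the C6 oxygen and the target needs the chlorovinyl group trans, and methyl cis, to that oxygen.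

## Roads not taken

**Alternative 1:** The cut is the C1–C6 bond, with reconnection of C4 to a lactone oxygen. Forward, the silyl ketene acetal of a six-membered lactone that carries a 2-chlorovinyl group on its carbinol carbon would rearrange through a boat transition state (ring-contracting Ireland–Claisen) to (1R,2R)-2-chloro-1-methylcyclohex-3-ene-1-carboxylic acid A1.
- Merits: the pericyclic step transfers one carbinol stereocentre to both C1 and C6, and the carboxyl group is a short distance from the chlorovinyl group. In one respect it is better than the chosen plan: the neopentylic C6–Cl stereocentre is made by C–C bond formation, not by a hindered substitution.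
- Weak points: A1 has a bare methylene at C3 and only an alkene at C4/C5. The halogenated quaternary C3 and the cis C4 chloride would still need an allylic oxidation, an exocyclic alkene, a regio- and face-selective bromochlorination and a separate C4 operation, all while the allylic C6 chloride of A1 is exposed to ionisation and allylic transposition. The enantiopure lactone with a defined chloroalkene geometry is itself a multistep target.
- Comparison: the chosen plan pays for its two late substitutions (steps 9 and 11) but obtains C3 complete in the ring-forming step and reaches 21 in eleven steps from a purchasable chiral enone; Alternative 1 would be clearly longer.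

**Alternative 2:** The cuts are C3–C4 and O–CH2 of an isoxazoline. Forward, a nitrile oxide generated at C4 would add across a tethered 2-chloroalkene to give (3aR,5R,6R)-3a,6-dichloro-5-[(E)-2-chloroethenyl]-5-methyl-3,3a,4,5,6,7-hexahydro-2,1-benzoxazole A2.
- Merits: the carbocycle, the C3–Cl quaternary centre and an oxygenated CH2 handle appear in one step, and C4 emerges at the ketone oxidation level after N–O cleavage, so the C4 end game would be the same as here. It is better in that the C6 chlorine can be placed on an open chain, where substitution is easier than on the ring.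
- Weak points: the C3 configuration would depend on a chair-like transition state controlled only by the remote C1 and C6. A2 is a 4-chloroisoxazoline with hydrogens on the adjacent O–CH2 and can lose HCl to an aromatic isoxazole. Reductive N–O cleavage would have to spare a tertiary α-chloride and a vinyl chloride. The open-chain precursor, with the quaternary C1 and the C6 chloride, needs its own asymmetric synthesis.
- Comparison: the chosen plan has ring-relayed stereocontrol from one purchased stereocentre, no reduction step in the presence of the sensitive C–Cl bonds, and delivers CH2Br directly.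

**Alternative 3:** The cut is C5–C6 (retro-aldol). Forward, the proline enamine of a methyl ketone would add to one of two enantiotopic formyl groups on a quaternary carbon to give (1S,2S)-2-hydroxy-1-methyl-4-oxocyclohexane-1-carbaldehyde A3.
- Merits: it is catalytic and asymmetric from an achiral chain, sets C1 and C6 together, and gives the formyl group ready for chloro-olefination, which would save the vinyl addition and ozonolysis. For the C1/C6 part it is shorter than steps 1–5 here.
- Weak points: A3 has a methylene at C3. Chlorine and bromomethyl would have to be introduced α to the ketone in two operations, differentiating C3 from C5 although enolisation toward C5 expels the C6 oxygen, and with no obvious control of the C3 configuration. The aldol itself must control both group and diastereoselection at a hindered dialdehyde and avoid dehydration. The chlorinations at C4 and C6 would be as hard as here.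
- Comparison: the chosen plan has regiochemically unambiguous formation of C3 with both substituents and a stereochemical model for it, at the price of a longer opening sequence.

Key step: step 7

Remark on the chemistry: the target locants C1–C6 are used for all intermediates (C3 is exocyclic before step 7), and enone 1 is taken as a purchasable single enantiomer.

## Route

Step 1
Reactants: 1 (4S)-4-[tert-butyl(dimethyl)silyl]oxycyclopent-2-en-1-one; 2 methylmagnesium bromide
Product: 3 tert-butyl-dimethyl-[(1S,2S)-2-methyl-4-trimethylsilyloxycyclopent-3-en-1-yl]oxysilane
Conditions: MeMgBr, CuBr·SMe2 (10 mol %), TMSCl, DMPU, THF, −78 °C; Et3N, cold aq. NaHCO3 work-up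
Reagents that add atoms: methylmagnesium bromide (2), C[Mg]Br; chlorotrimethylsilane, C[Si](C)(C)Cl
Why: Copper-catalysed conjugate addition of a Grignard reagent with in situ silylation of the enolate; methyl should add to C1 anti to the C6 silyloxy group (a temporary stereocentre), and trapping as the silyl enol ether keeps the β-silyloxy ketone from eliminating and fixes the enol double bond between C2 and C4 for step 2.

Step 2
Reactants: 3 tert-butyl-dimethyl-[(1S,2S)-2-methyl-4-trimethylsilyloxycyclopent-3-en-1-yl]oxysilane
Product: 4 (4S)-4-[tert-butyl(dimethyl)silyl]oxy-3-methylcyclopent-2-en-1-one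
Conditions: Pd(OAc)2 (10 mol %), O2 (1 atm), DMSO, 25 °C
Reagents that add atoms: none
Why: Saegusa–Ito oxidation; the palladium enolate at C2 should lose the C1 hydrogen by β-hydride elimination, which regenerates the enone with methyl on the β-carbon, while O2 returns zerovalent palladium to divalent palladium. The C6 stereocentre is not involved.

Step 3
Reactants: 4 (4S)-4-[tert-butyl(dimethyl)silyl]oxy-3-methylcyclopent-2-en-1-one; 5 vinylmagnesium bromide
Product: 7 (3R,4S)-4-[tert-butyl(dimethyl)silyl]oxy-3-ethenyl-3-methylcyclopentan-1-one, via trimethylsilyl enol ether 6 (not isolated)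
Conditions: CH2=CHMgBr, CuBr·SMe2 (20 mol %), TMSCl, DMPU, THF, −78 → −40 °C; then 1 M HCl, THF, 0 °C
Reagents that add atoms: vinylmagnesium bromide (5), C=C[Mg]Br
Why: Copper-catalysed, chlorosilane-accelerated conjugate addition to a β,β-disubstituted enone; vinyl should enter anti to the adjacent silyloxy group, which sets the quaternary C1 with methyl cis and vinyl trans to the C6 oxygen. Brief acid hydrolysis of enol ether 6 gives the ketone without base, so the β-silyloxy group is not eliminated.

Step 4
Reactants: 7 (3R,4S)-4-[tert-butyl(dimethyl)silyl]oxy-3-ethenyl-3-methylcyclopentan-1-one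
Product: 9 (1S,2S)-2-[tert-butyl(dimethyl)silyl]oxy-1-methyl-4-oxocyclopentane-1-carbaldehyde, via ozonide 8 (not isolated)
Conditions: O3, CH2Cl2, −78 °C; then Me2S, −78 °C → rt
Reagents that add atoms: ozone, [O-][O+]=O
Why: Ozonolysis with reductive work-up; the vinyl group is the only alkene present, and the aldehyde has no α-hydrogen, so C1 cannot epimerise.

Step 5
Reactants: 9 (1S,2S)-2-[tert-butyl(dimethyl)silyl]oxy-1-methyl-4-oxocyclopentane-1-carbaldehyde; 10 chloroform
Product: 11 (3R,4S)-4-[tert-butyl(dimethyl)silyl]oxy-3-[(E)-2-chloroethenyl]-3-methylcyclopentan-1-one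
Conditions: CrCl2 (6 equiv), CHCl3 (2 equiv), THF, 65 °C
Reagents that add atoms: chloroform (10), ClC(Cl)Cl
Why: Takai olefination; the geminal dichromium species from chloroform should add to the aldehyde much faster than to the ring ketone and give the (E)-chloroalkene.

Step 6
Reactants: 11 (3R,4S)-4-[tert-butyl(dimethyl)silyl]oxy-3-[(E)-2-chloroethenyl]-3-methylcyclopentan-1-one; 12 chloroethene
Product: 14 (1S,3R,4S)-4-[tert-butyl(dimethyl)silyl]oxy-1-(1-chloroethenyl)-3-[(E)-2-chloroethenyl]-3-methylcyclopentan-1-ol, via 1-chloroethenyllithium 13 (not isolated)
Conditions: CH2=CHCl (1.5 equiv), s-BuLi (1.3 equiv), THF/Et2O/pentane (4:1:1), −110 °C; then 11, −110 → −90 °C; AcOH, THF, −90 °C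
Reagents that add atoms: chloroethene (12), C=CCl
Why: α-Lithiation of vinyl chloride and 1,2-addition of the vinyl carbenoid to a ketone, kept below its decomposition temperature and with no free alkyllithium left. In the half-chair of 11 with silyloxy and chlorovinyl groups pseudo-equatorial, the C1 methyl is pseudo-axial on the face that also carries the silyloxy group, so the nucleophile should enter from the other face and place the C4 hydroxyl cis to the C6 oxygen.

Step 7
Reactants: 14 (1S,3R,4S)-4-[tert-butyl(dimethyl)silyl]oxy-1-(1-chloroethenyl)-3-[(E)-2-chloroethenyl]-3-methylcyclopentan-1-ol; 15 N-bromosuccinimide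
Product: 16 (2R,4R,5S)-2-(bromomethyl)-5-[tert-butyl(dimethyl)silyl]oxy-2-chloro-4-[(E)-2-chloroethenyl]-4-methylcyclohexan-1-one
Conditions: NBS (1.1 equiv), (CF3)2CHOH/CH2Cl2 (1:4), −20 → 0 °C, dark
Reagents that add atoms: N-bromosuccinimide (15), O=C1CCC(=O)N1Br
Why: Proposed new method: electrophilic bromine should add to the unsubstituted terminus of the 1-chlorovinyl group, the developing α-chloro carbocation at C3 is captured by a 1,2-shift of ring carbon C2 from the carbinol carbon C4, and loss of the hydroxyl proton leaves the C4 ketone, so that C2–C3 and CH2–Br form in one event. The closest known reaction type is the halonium-induced semipinacol ring expansion of 1-alkenylcycloalkanols to 2-(halomethyl)cycloalkanones, which has not been shown with chlorine on the carbinol-bound alkene carbon; the chlorine lowers the nucleophilicity of the alkene but stabilises the cation on the correct carbon, and the hydrogen-bond-donating solvent is chosen to raise the electrophilicity of the bromine source. The six-membered ring is closed by ring enlargement, C2 moving from C4 to the exocyclic C3, and not by cyclisation of a chain. The new stereocentre C3 is controlled by the configuration of C4: in the reactive rotamer the C–Cl bond lies over C5 and away from the C–O bond, C2 bonds to the alkene face it already faces and bromine arrives anti to it, which puts chlorine cis to the C1 chlorovinyl group. Two selectivities are needed: C2 must migrate in preference to C5, which rests on the inductive deactivation of C5 by the silyloxy-bearing C6, and bromine must choose the 1-chlorovinyl group over the (E)-2-chlorovinyl group, which is expected because only the former has an unhindered CH2 terminus and leads to a tertiary, chlorine-stabilised cation.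

Step 8
Reactants: 16 (2R,4R,5S)-2-(bromomethyl)-5-[tert-butyl(dimethyl)silyl]oxy-2-chloro-4-[(E)-2-chloroethenyl]-4-methylcyclohexan-1-one
Product: 17 (1R,2R,4R,5S)-2-(bromomethyl)-5-[tert-butyl(dimethyl)silyl]oxy-2-chloro-4-[(E)-2-chloroethenyl]-4-methylcyclohexan-1-ol
Conditions: LiBH(s-Bu)3, THF, −78 °C; AcOH, −78 °C
Reagents that add atoms: none
Why: Ketone reduction with a bulky trialkylborohydride; in the chair with the C3 chlorine axial the C6 silyloxy group is axial on the opposite face and blocks axial attack, so hydride should attack equatorially and give the axial alcohol, cis to the C6 oxygen and trans to the C3 chlorine. The cold acidic quench keeps the trans-chlorohydrin alkoxide from closing to an epoxide.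

Step 9
Reactants: 17 (1R,2R,4R,5S)-2-(bromomethyl)-5-[tert-butyl(dimethyl)silyl]oxy-2-chloro-4-[(E)-2-chloroethenyl]-4-methylcyclohexan-1-ol; 18 N-chlorosuccinimide
Product: 19 tert-butyl-[(1S,2R,4R,5S)-4-(bromomethyl)-4,5-dichloro-2-[(E)-2-chloroethenyl]-2-methylcyclohexyl]oxy-dimethylsilane
Conditions: PPh3 (3 equiv), NCS (3 equiv), THF, 0 °C → rt
Reagents that add atoms: N-chlorosuccinimide (18), O=C1CCC(=O)N1Cl
Why: Appel-type deoxychlorination through an alkoxyphosphonium salt displaced by chloride with inversion, the reaction type that turns trans-chlorohydrins into cis-1,2-dichlorides. Once the bulky oxyphosphonium group avoids the 1,3-diaxial contact with the C6 silyloxy group it is equatorial, where the C3 chlorine is gauche to it and cannot bridge and no anti hydrogen is available for elimination; the near-neutral medium should leave the silyl ether intact.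

Step 10
Reactants: 19 tert-butyl-[(1S,2R,4R,5S)-4-(bromomethyl)-4,5-dichloro-2-[(E)-2-chloroethenyl]-2-methylcyclohexyl]oxy-dimethylsilane
Product: 20 (1S,2R,4R,5S)-4-(bromomethyl)-4,5-dichloro-2-[(E)-2-chloroethenyl]-2-methylcyclohexan-1-ol
Conditions: HF (48 % aq.), MeCN, 0 °C → rt
Reagents that add atoms: none
Why: Acidic fluoride cleavage of a silyl ether; basic fluoride is avoided because the tertiary and secondary chlorides could eliminate.

Step 11
Reactants: 20 (1S,2R,4R,5S)-4-(bromomethyl)-4,5-dichloro-2-[(E)-2-chloroethenyl]-2-methylcyclohexan-1-ol; 18 N-chlorosuccinimide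
Product: 21 violacene, (1R,2S,4R,5R)-1-(bromomethyl)-1,2,4-trichloro-5-[(E)-2-chloroethenyl]-5-methylcyclohexane
Conditions: PPh3 (3 equiv), NCS (3 equiv), THF, rt → 45 °C
Reagents that add atoms: N-chlorosuccinimide (18), O=C1CCC(=O)N1Cl
Why: Appel-type deoxychlorination with inversion at C6, a substitution of the kind that has precedent on secondary cyclohexanols next to a methyl- and vinyl-bearing quaternary carbon. Backside entry of chloride should turn the C6 oxygen (cis to methyl) into the C6 chlorine cis to the chlorovinyl group; the neopentylic primary bromide is not expected to exchange.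

## Compound list

1 | (4S)-4-[tert-butyl(dimethyl)silyl]oxycyclopent-2-en-1-one | O=C1C=C[C@@H](O[Si](C)(C)C(C)(C)C)C1 | starting material
2 | methylmagnesium bromide | C[Mg]Br | starting material
3 | tert-butyl-dimethyl-[(1S,2S)-2-methyl-4-trimethylsilyloxycyclopent-3-en-1-yl]oxysilane | C[C@H]1C=C(O[Si](C)(C)C)C[C@@H]1O[Si](C)(C)C(C)(C)C | intermediate
4 | (4S)-4-[tert-butyl(dimethyl)silyl]oxy-3-methylcyclopent-2-en-1-one | CC1=CC(=O)C[C@@H]1O[Si](C)(C)C(C)(C)C | intermediate
5 | vinylmagnesium bromide | C=C[Mg]Br | starting material
6 | tert-butyl-[(1S,2S)-2-ethenyl-2-methyl-4-trimethylsilyloxycyclopent-3-en-1-yl]oxy-dimethylsilane | C[C@]1(C=C)C=C(O[Si](C)(C)C)C[C@@H]1O[Si](C)(C)C(C)(C)C | intermediate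
7 | (3R,4S)-4-[tert-butyl(dimethyl)silyl]oxy-3-ethenyl-3-methylcyclopentan-1-one | C[C@]1(C=C)CC(=O)C[C@@H]1O[Si](C)(C)C(C)(C)C | intermediate
8 | (3S,4S)-4-[tert-butyl(dimethyl)silyl]oxy-3-methyl-3-(1,2,4-trioxolan-3-yl)cyclopentan-1-one, both epimers at the trioxolane carbon | C[C@]1(C2OCOO2)CC(=O)C[C@@H]1O[Si](C)(C)C(C)(C)C | intermediate
9 | (1S,2S)-2-[tert-butyl(dimethyl)silyl]oxy-1-methyl-4-oxocyclopentane-1-carbaldehyde | C[C@]1(C=O)CC(=O)C[C@@H]1O[Si](C)(C)C(C)(C)C | intermediate
10 | chloroform | ClC(Cl)Cl | starting material
11 | (3R,4S)-4-[tert-butyl(dimethyl)silyl]oxy-3-[(E)-2-chloroethenyl]-3-methylcyclopentan-1-one | C[C@]1(/C=C/Cl)CC(=O)C[C@@H]1O[Si](C)(C)C(C)(C)C | intermediate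
12 | chloroethene | C=CCl | starting material
13 | 1-chloroethenyllithium | [Li]C(Cl)=C | intermediate
14 | (1S,3R,4S)-4-[tert-butyl(dimethyl)silyl]oxy-1-(1-chloroethenyl)-3-[(E)-2-chloroethenyl]-3-methylcyclopentan-1-ol | C[C@]1(/C=C/Cl)C[C@@](O)(C(Cl)=C)C[C@@H]1O[Si](C)(C)C(C)(C)C | intermediate
15 | N-bromosuccinimide | O=C1CCC(=O)N1Br | starting material
16 | (2R,4R,5S)-2-(bromomethyl)-5-[tert-butyl(dimethyl)silyl]oxy-2-chloro-4-[(E)-2-chloroethenyl]-4-methylcyclohexan-1-one | C[C@]1(/C=C/Cl)C[C@](Cl)(CBr)C(=O)C[C@@H]1O[Si](C)(C)C(C)(C)C | intermediate
17 | (1R,2R,4R,5S)-2-(bromomethyl)-5-[tert-butyl(dimethyl)silyl]oxy-2-chloro-4-[(E)-2-chloroethenyl]-4-methylcyclohexan-1-ol | C[C@]1(/C=C/Cl)C[C@](Cl)(CBr)[C@H](O)C[C@@H]1O[Si](C)(C)C(C)(C)C | intermediate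
18 | N-chlorosuccinimide | O=C1CCC(=O)N1Cl | starting material
19 | tert-butyl-[(1S,2R,4R,5S)-4-(bromomethyl)-4,5-dichloro-2-[(E)-2-chloroethenyl]-2-methylcyclohexyl]oxy-dimethylsilane | C[C@]1(/C=C/Cl)C[C@](Cl)(CBr)[C@@H](Cl)C[C@@H]1O[Si](C)(C)C(C)(C)C | intermediate
20 | (1S,2R,4R,5S)-4-(bromomethyl)-4,5-dichloro-2-[(E)-2-chloroethenyl]-2-methylcyclohexan-1-ol | C[C@]1(/C=C/Cl)C[C@](Cl)(CBr)[C@@H](Cl)C[C@@H]1O | intermediate
21 | violacene, (1R,2S,4R,5R)-1-(bromomethyl)-1,2,4-trichloro-5-[(E)-2-chloroethenyl]-5-methylcyclohexane | C[C@]1(/C=C/Cl)C[C@](Cl)(CBr)[C@@H](Cl)C[C@H]1Cl | target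

## Step count and least certain steps

Total: 11 steps. Longest linear sequence: 11 steps (1 → 21).

**Step 7 (key step).**
- Risk: sluggish bromination of the chlorine-deactivated alkene, so that the cation is intercepted by the neighbouring hydroxyl or the solvent before the shift, or migration of C5 in place of C2. The chlorine lowers alkene nucleophilicity, the cyclopentane-to-cyclohexane enlargement releases little strain, and the two candidate methylenes differ only in their β-substituents.
- Fallback (known reactions only), from 11 back to 16: addition of vinylmagnesium bromide 5 with CeCl3 would give (1S,3R,4S)-4-[tert-butyl(dimethyl)silyl]oxy-3-[(E)-2-chloroethenyl]-1-ethenyl-3-methylcyclopentan-1-ol F1. Its ring expansion with 15, the parent halonium-induced semipinacol of 1-vinylcycloalkanols, would give (2RS,4R,5S)-2-(bromomethyl)-5-[tert-butyl(dimethyl)silyl]oxy-4-[(E)-2-chloroethenyl]-4-methylcyclohexan-1-one F2. α-Chlorination with SO2Cl2 in CH2Cl2 at 0 °C, which attacks the more substituted acid-formed enol, should then place chlorine on C3 anti to the axial C1 methyl and return to 16. This path does not depend on the carbinol configuration; the choice between C2 and C5 migration would be tested on F1.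

**Step 6.**
- Risk: α-elimination of the vinyl carbenoid before it adds, enolisation of the β-silyloxy ketone followed by loss of the silyloxy group, or incomplete facial selectivity at the carbonyl.
- Fallback, from 11 back to 14: ethynylmagnesium bromide with CeCl3 in THF would give (1S,3R,4S)-4-[tert-butyl(dimethyl)silyl]oxy-3-[(E)-2-chloroethenyl]-1-ethynyl-3-methylcyclopentan-1-ol F3. Markovnikov hydrochlorination of the terminal alkyne with HCl·DMPU and catalytic (Ph3P)AuNTf2 would then give 14, so no carbenoid is needed.

**Step 8.**
- Risk: hydride delivery anti to the axial C3 chlorine (the electronically preferred trajectory of α-chloro ketones), which would give the C4 epimer, or closure of the chlorohydrin alkoxide to an epoxide.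
- Fallback, from 16 back to 21: aqueous HF in MeCN would give (2R,4R,5S)-2-(bromomethyl)-2-chloro-4-[(E)-2-chloroethenyl]-5-hydroxy-4-methylcyclohexan-1-one F4. Narasaka–Prasad reduction (Et2BOMe, NaBH4, THF/MeOH, −78 °C), in which the boron chelate between the C6 oxygen and the carbonyl closes that face, would give (1S,3R,4R,6R)-4-(bromomethyl)-4-chloro-6-[(E)-2-chloroethenyl]-6-methylcyclohexane-1,3-diol F5. Excess PPh3/18 would replace both hydroxyls with inversion and give 21.

**Step 9.**
- Risk: bridging by the C3 chlorine if the oxyphosphonium group reacts from an axial position (retention or chlorine shift), or elimination toward C5.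
- Fallback, from 17 back to 19: Tf2O and pyridine at −40 °C would give [(1R,2R,4R,5S)-2-(bromomethyl)-5-[tert-butyl(dimethyl)silyl]oxy-2-chloro-4-[(E)-2-chloroethenyl]-4-methylcyclohexyl] trifluoromethanesulfonate F6. This isolated sulfonate would be displaced by Bu4NCl in toluene, a direct substitution by free chloride in a non-ionising solvent.

**Step 11.**
- Risk: elimination to the C5–C6 alkene or a 1,2-shift of the chlorovinyl group from C1 in place of backside substitution at the neopentylic C6 of a cyclohexane.

## Further compounds

F1 | step 7 | (1S,3R,4S)-4-[tert-butyl(dimethyl)silyl]oxy-3-[(E)-2-chloroethenyl]-1-ethenyl-3-methylcyclopentan-1-ol | C[C@]1(/C=C/Cl)C[C@@](O)(C=C)C[C@@H]1O[Si](C)(C)C(C)(C)C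
F2 | step 7 | (2RS,4R,5S)-2-(bromomethyl)-5-[tert-butyl(dimethyl)silyl]oxy-4-[(E)-2-chloroethenyl]-4-methylcyclohexan-1-one | C[C@]1(/C=C/Cl)CC(CBr)C(=O)C[C@@H]1O[Si](C)(C)C(C)(C)C
F3 | step 6 | (1S,3R,4S)-4-[tert-butyl(dimethyl)silyl]oxy-3-[(E)-2-chloroethenyl]-1-ethynyl-3-methylcyclopentan-1-ol | C[C@]1(/C=C/Cl)C[C@@](O)(C#C)C[C@@H]1O[Si](C)(C)C(C)(C)C
F4 | step 8 | (2R,4R,5S)-2-(bromomethyl)-2-chloro-4-[(E)-2-chloroethenyl]-5-hydroxy-4-methylcyclohexan-1-one | C[C@]1(/C=C/Cl)C[C@](Cl)(CBr)C(=O)C[C@@H]1O
F5 | step 8 | (1S,3R,4R,6R)-4-(bromomethyl)-4-chloro-6-[(E)-2-chloroethenyl]-6-methylcyclohexane-1,3-diol | C[C@]1(/C=C/Cl)C[C@](Cl)(CBr)[C@H](O)C[C@@H]1O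
F6 | step 9 | [(1R,2R,4R,5S)-2-(bromomethyl)-5-[tert-butyl(dimethyl)silyl]oxy-2-chloro-4-[(E)-2-chloroethenyl]-4-methylcyclohexyl] trifluoromethanesulfonate | C[C@]1(/C=C/Cl)C[C@](Cl)(CBr)[C@H](OS(=O)(=O)C(F)(F)F)C[C@@H]1O[Si](C)(C)C(C)(C)C
A1 | alternative 1 | (1R,2R)-2-chloro-1-methylcyclohex-3-ene-1-carboxylic acid | C[C@]1(C(O)=O)CCC=C[C@H]1Cl
A2 | alternative 2 | (3aR,5R,6R)-3a,6-dichloro-5-[(E)-2-chloroethenyl]-5-methyl-3,3a,4,5,6,7-hexahydro-2,1-benzoxazole | C[C@]1(/C=C/Cl)C[C@]2(Cl)CON=C2C[C@H]1Cl
A3 | alternative 3 | (1S,2S)-2-hydroxy-1-methyl-4-oxocyclohexane-1-carbaldehyde | C[C@]1(C=O)CCC(=O)C[C@@H]1O
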